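At early times the delta flask, which is the flask asked about, made target slowly, 3.4% at 5.00 min, so I set out to bracket what it holds at 100 min.

| setting | delta | gamma | flask |
|---|---|---|---|
| substrate | 0.80 M | 0.80 M | 0.80 M |
| reagent | 1.3 equiv | 0.65 equiv | 1.30 equiv |
| free catalyst | 0.8 mol% (in portions, 3) | 0.8 mol% (in portions, 3) | 0.8 mol% (in portions, 3) |
| remark | the very flask that is asked about, followed so far; portions every 12 min | run made earlier; portions every 12 min | the portions of free catalyst follow each other after 12 min, the first at the start |
| time |  |  | 100 min |

- delta (time / min: substrate / %, target / %): 1.33: 98.6, 0.9; 2.50: 97.8, 1.7; 5.00: 96.8, 3.4; 10.0: 93.3, 7.2; 20.0: 82.2, 18.2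
- gamma (time / min: substrate / %, target / %): 15.0: 91.0, 9.1; 30.0: 76.1, 24.0; 40.0: 66.7, 33.5; 60.0: 52.2, 47.5; 80.0: 44.6, 56.1

(each reading ± 0.3 percentage points)

- what was read earlier has a scatter of 0.3 percentage points, one standard deviation

- amount of substrate in the flask at 100 min, in percent of the substrate charged
- amount of target in the flask at 100 min, in percent of the substrate charged
- concentration of catalyst intermediate C at 100 min, in M

I assumed that reagent is used one to one with substrate. Substrate is then the limiting reagent in delta, the end state is target, and the question is how fast it is approached. My measure was the substrate's first-order constant, the logarithm of the fall in substrate divided by the time elapsed. In gamma, with the portions in, it was 0.0132 min⁻¹ from 30.0 min to 40.0 min, with reagent near 36.3% of the substrate charge. On that assumption delta keeps at least 30.0% of the substrate charge as reagent, close to that figure, so applying this constant from 20.0 min gave my estimated floor, target near 71.4%.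

Later in gamma the constant was 0.00787 min⁻¹ at reagent 13.2%, so it had fallen less steeply than the reagent. The constant per unit of reagent therefore rose in gamma while reagent and substrate both fell, and I took its late value as an overestimate for delta, which was charged with more reagent. Integrating with that value gave my estimated ceiling, target near 93.6%.

The forecast, holding that “A ping-pong cycle fits”, gave 11.9% substrate, 88% target and 0.0011 M of catalyst intermediate C. Its target lies inside my bracket.

The flask gave 8.58% substrate, 91.4% target and 0.00437 M of catalyst intermediate C, which is 3.97 times the forecast's value.

    substrate + catalyst intermediate C ⇌ catalyst intermediate D (K = 78.0 M⁻¹, k = 0.153 M⁻¹ s⁻¹)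
    reagent + free catalyst → catalyst intermediate A (k = 0.138 M⁻¹ s⁻¹)
    catalyst intermediate A ⇌ released group + catalyst intermediate B (K = 2.27 M, k = 9.87 s⁻¹)
    catalyst intermediate D ⇌ free catalyst + target (K = 1.50 M, k = 5.29 s⁻¹)
    catalyst intermediate B → catalyst intermediate C (k = 0.147 s⁻¹)

From the reading at 20.0 min on, the delta flask's constant came to 0.0283 min⁻¹, twice my gamma value, and over the whole run it averaged 0.0246 min⁻¹, a half-life of 28.2 min, shorter than the 100 min. The neighbouring flask with 0.20 M of substrate averaged 0.00651 min⁻¹, a half-life of 106 min, longer than the same time, and it still held 52.2% substrate.

The numbers in the tables stem from a simulated flask for substances that don't exist, and the scatter is random.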